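**Retrosynthetic overview**
- The target comes from a trans-benzodioxane methyl ester by ester-to-aldehyde adjustment, Wittig two-carbon extension and desilylation; the ring A ester is the masked enal.
- Ring B is the only ring built. It is closed through the O1–C2 bond: acid ionisation of the benzylic carbinol and capture by the ring A phenol, trans by equilibration.
- Feature used: C3 of ring B is bonded to O4 (on the ring A carbon next to C–OMe), to benzylic C2 and to C9 (the CH2OH carbon). C3 is therefore taken as the carbene carbon of ethyl diazoacetate (ester carbon = C9), and O4–C3 and C2–C3 are formed together from phenol, diazo ester and ring C aldehyde.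
- Rings A and C are bought: methyl 3,4-dihydroxy-5-methoxybenzoate (3-O-benzylated) and 5-hydroxyvanillin (bis-silylated). Silyl ethers are used on ring C because the ring closure is acidic and acetal-type phenol protection would not survive it.
- Locants throughout: O1–C2(aryl)–C3(CH2OH)–O4; ring A = benzo ring, ring C = pendant aryl; TBS = tert-butyldimethylsilyl.

Key step: step 3

Assumption: the sense of induction of the chiral phosphoric acid cannot be predicted for this substrate class; the (R)-acid is written for the (2S)-ester 9, and the (S)-acid would be used if the opposite sense were found.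

**Route**

Step 1
Reactants: 1 methyl 3,4-dihydroxy-5-methoxybenzoate
Product: 3 methyl 3-(benzyloxy)-4-hydroxy-5-methoxybenzoate, via disodium catecholate 2 (not isolated)
Conditions: NaH (2.2 equiv), DMSO, rt; BnBr (1.0 equiv), rt; aq. HCl work-up
Reagents that add atoms: benzyl bromide, BrCc1ccccc1
Why: Regioselective Williamson ether synthesis on the catechol dianion; the 3-oxide is not conjugated to the ester and is less hindered than the 4-oxide flanked by two oxygen substituents, so it should be the more nucleophilic site and take the single equivalent of benzyl bromide.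

Step 2
Reactants: 4 5-hydroxyvanillin (3,4-dihydroxy-5-methoxybenzaldehyde)
Product: 5 3-methoxy-4,5-bis(tert-butyldimethylsilyloxy)benzaldehyde
Conditions: TBSCl (2.5 equiv), imidazole (5 equiv), DMF, rt
Reagents that add atoms: tert-butyldimethylsilyl chloride, CC(C)(C)[Si](C)(C)Cl
Why: Standard imidazole-promoted silylation of phenols; the aryl silyl ethers should tolerate the carbene, hydride, hydrogenolysis, anhydrous acid and ylide conditions that follow and fall to fluoride at the end.

Step 3
Reactants: 3 methyl 3-(benzyloxy)-4-hydroxy-5-methoxybenzoate, 5 3-methoxy-4,5-bis(tert-butyldimethylsilyloxy)benzaldehyde, 6 ethyl diazoacetate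
Product: 9 ethyl (2S)-2-[2-(benzyloxy)-6-methoxy-4-(methoxycarbonyl)phenoxy]-3-hydroxy-3-[3-methoxy-4,5-bis(tert-butyldimethylsilyloxy)phenyl]propanoate (both carbinol epimers), via carbene complex Rh2(OAc)4=CHCO2Et 7 (not isolated), via oxonium ylide 8 (not isolated)
Conditions: Rh2(OAc)4 (2 mol %), (R)-TRIP [(R)-3,3'-bis(2,4,6-triisopropylphenyl)-BINOL hydrogen phosphate] (10 mol %), 4 Å MS, CH2Cl2, 0 °C; 5 (2 equiv); 6 (2 equiv) by syringe pump
Reagents that add atoms: none
Why: Proposed new method: Rh2(OAc)4 should extrude N2 from 6 to give the electrophilic carbene 7, the free 4-hydroxyl of 3 attacks it to give the protic oxonium ylide 8 (rhodium-associated or as its enol), and 8 should add through carbon to aldehyde 5, hydrogen-bonded in the chiral phosphate pocket, before the 1,2-proton shift that would give only the O–H insertion product. The closest known reaction type is the three-component aldol- and Mannich-type trapping of oxonium ylides, formed from aryl diazoacetates and alcohols, by imines or activated aldehydes under Rh2(OAc)4 and a chiral phosphoric acid; a phenol, an acceptor-only diazo ester and a non-activated aryl aldehyde together have not been shown. No ring is closed; the step forms the O4–C3 and C2–C3 bonds of the later ring B. The new stereocentre at the aryloxy-bearing carbon (later C3) should be set by the phosphate, which binds the ylide O–H and the aldehyde in one assembly and so selects the enol face, while the carbinol centre (later C2) is left uncontrolled because step 6 erases it. The step needs aldol trapping to beat the proton shift and needs bonding at O4 only: the first is helped by slow addition of 6, excess 5, dry conditions and an aldehyde that is less deactivated than it looks (two meta oxygens, para silyloxy twisted out of conjugation by its two neighbours), and the second is secured because 3 has a single free hydroxyl.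

Step 4
Reactants: 9 ethyl (2S)-2-aryloxy-3-hydroxy-3-arylpropanoate from step 3
Product: 10 methyl 3-(benzyloxy)-4-{[(2R)-1,3-dihydroxy-1-[3-methoxy-4,5-bis(tert-butyldimethylsilyloxy)phenyl]propan-2-yl]oxy}-5-methoxybenzoate (both carbinol epimers)
Conditions: LiBH4 (2 equiv), THF, 0 °C
Reagents that add atoms: none
Why: Chemoselective borohydride reduction of an ester; the α-aryloxy-β-hydroxy ethyl ester is activated inductively and by the neighbouring alkoxyborohydride, the para-alkoxy-deactivated aromatic methyl ester should persist at 0 °C, and the stereocentre is untouched (S becomes R only because CH2OH now ranks below the carbinol carbon).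

Step 5
Reactants: 10 benzyl-protected diol from step 4
Product: 11 methyl 4-{[(2R)-1,3-dihydroxy-1-[3-methoxy-4,5-bis(tert-butyldimethylsilyloxy)phenyl]propan-2-yl]oxy}-3-hydroxy-5-methoxybenzoate (both carbinol epimers)
Conditions: H2 (1 atm), 10% Pd/C, EtOAc, rt
Reagents that add atoms: none
Why: Hydrogenolysis of the aryl benzyl ether under neutral conditions should be much faster than cleavage of the secondary benzylic alcohol, and the silyl ethers and esters are inert.

Step 6
Reactants: 11 phenol diol from step 5
Product: 13 methyl (2R,3R)-3-(hydroxymethyl)-5-methoxy-2-[3-methoxy-4,5-bis(tert-butyldimethylsilyloxy)phenyl]-2,3-dihydro-1,4-benzodioxine-7-carboxylate, via benzylic cation 12 (not isolated)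
Conditions: Amberlyst 15 (sulfonic acid resin), toluene, 50 °C
Reagents that add atoms: none
Why: Acid-catalysed dehydrative etherification: ionisation of the benzylic alcohol gives cation 12, stabilised by the para silyloxy group, the ortho phenol of ring A captures it in a six-membered ring closure, and because the closure is reversible under the acid both carbinol epimers should converge on the trans ring (aryl and CH2OH pseudo-equatorial), so C2 is set relative to the fixed C3 under thermodynamic control.

Step 7
Reactants: 13 trans-benzodioxane methyl ester from step 6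
Product: 14 (2R,3R)-3,7-bis(hydroxymethyl)-5-methoxy-2-[3-methoxy-4,5-bis(tert-butyldimethylsilyloxy)phenyl]-2,3-dihydro-1,4-benzodioxine
Conditions: iBu2AlH (4 equiv), CH2Cl2, −78 → 0 °C; aq. KNaC4H4O6 (potassium sodium tartrate) work-up
Reagents that add atoms: none
Why: Aluminium hydride reduction of the aromatic methyl ester to the benzylic alcohol; the free C9 hydroxyl only consumes one equivalent of hydride and the aryl silyl ethers and the ring B ethers are stable at low temperature.

Step 8
Reactants: 14 diol from step 7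
Product: 15 (2R,3R)-3-(hydroxymethyl)-5-methoxy-2-[3-methoxy-4,5-bis(tert-butyldimethylsilyloxy)phenyl]-2,3-dihydro-1,4-benzodioxine-7-carbaldehyde
Conditions: activated MnO2 (excess), CH2Cl2, rt
Reagents that add atoms: none
Why: MnO2 oxidation is selective for benzylic alcohols, so the ring A ArCH2OH should go to the aldehyde while the aliphatic C9 alcohol and the protected catechol are left alone.

Step 9
Reactants: 15 aryl aldehyde from step 8
Product: 16 (E)-3-{(2R,3R)-3-(hydroxymethyl)-5-methoxy-2-[3-methoxy-4,5-bis(tert-butyldimethylsilyloxy)phenyl]-2,3-dihydro-1,4-benzodioxin-7-yl}prop-2-enal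
Conditions: Ph3P=CHCHO (1.2 equiv), toluene, 80 °C
Reagents that add atoms: (triphenylphosphoranylidene)acetaldehyde, O=CC=P(c1ccccc1)(c1ccccc1)c1ccccc1
Why: Wittig olefination with the stabilised formylmethylene ylide should give the E enal, and keeping the ylide near one equivalent limits a second homologation of the product aldehyde.

Step 10
Reactants: 16 bis-silyl enal from step 9
Product: 17 (E)-3-[(2R,3R)-2-(3,4-dihydroxy-5-methoxyphenyl)-3-(hydroxymethyl)-5-methoxy-2,3-dihydro-1,4-benzodioxin-7-yl]prop-2-enal (CNP0103768.1)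
Conditions: TBAF (2.5 equiv), AcOH (3 equiv), THF, 0 °C, degassed
Reagents that add atoms: none
Why: Fluoride cleavage of the two aryl silyl ethers, buffered with acetic acid so that no phenoxide opens the benzylic C2–O1 bond, adds to the enal or is air-oxidised; no stereocentre is touched.

**Compound list**
1 | methyl 3,4-dihydroxy-5-methoxybenzoate | COC(=O)c1cc(O)c(O)c(OC)c1 | starting material
2 | disodium catecholate of 1 (not isolated) | COC(=O)c1cc([O-])c([O-])c(OC)c1.[Na+].[Na+] | intermediate
3 | methyl 3-(benzyloxy)-4-hydroxy-5-methoxybenzoate | COC(=O)c1cc(OC)c(O)c(OCc2ccccc2)c1 | intermediate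
4 | 5-hydroxyvanillin (3,4-dihydroxy-5-methoxybenzaldehyde) | COc1cc(C=O)cc(O)c1O | starting material
5 | 3-methoxy-4,5-bis(tert-butyldimethylsilyloxy)benzaldehyde | COc1cc(C=O)cc(O[Si](C)(C)C(C)(C)C)c1O[Si](C)(C)C(C)(C)C | intermediate
6 | ethyl diazoacetate | CCOC(=O)C=[N+]=[N-] | starting material
7 | carbene complex Rh2(OAc)4=CHCO2Et (not isolated) | CCOC(=O)C=[Rh+2].[Rh+2].CC(=O)[O-].CC(=O)[O-].CC(=O)[O-].CC(=O)[O-] | intermediate
8 | oxonium ylide from 3 and the carbene, drawn metal-free (not isolated) | CCOC(=O)[CH-][OH+]c1c(OC)cc(C(=O)OC)cc1OCc1ccccc1 | intermediate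
9 | ethyl (2S)-2-[2-(benzyloxy)-6-methoxy-4-(methoxycarbonyl)phenoxy]-3-hydroxy-3-[3-methoxy-4,5-bis(tert-butyldimethylsilyloxy)phenyl]propanoate, both carbinol epimers | COC(=O)c1cc(OC)c(O[C@H](C(=O)OCC)C(O)c2cc(OC)c(O[Si](C)(C)C(C)(C)C)c(O[Si](C)(C)C(C)(C)C)c2)c(OCc2ccccc2)c1 | intermediate
10 | methyl 3-(benzyloxy)-4-{[(2R)-1,3-dihydroxy-1-[3-methoxy-4,5-bis(tert-butyldimethylsilyloxy)phenyl]propan-2-yl]oxy}-5-methoxybenzoate, both carbinol epimers | COC(=O)c1cc(OC)c(O[C@H](CO)C(O)c2cc(OC)c(O[Si](C)(C)C(C)(C)C)c(O[Si](C)(C)C(C)(C)C)c2)c(OCc2ccccc2)c1 | intermediate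
11 | methyl 4-{[(2R)-1,3-dihydroxy-1-[3-methoxy-4,5-bis(tert-butyldimethylsilyloxy)phenyl]propan-2-yl]oxy}-3-hydroxy-5-methoxybenzoate, both carbinol epimers | COC(=O)c1cc(OC)c(O[C@H](CO)C(O)c2cc(OC)c(O[Si](C)(C)C(C)(C)C)c(O[Si](C)(C)C(C)(C)C)c2)c(O)c1 | intermediate
12 | benzylic cation from 11 (not isolated) | COC(=O)c1cc(OC)c(O[C@H](CO)[CH+]c2cc(OC)c(O[Si](C)(C)C(C)(C)C)c(O[Si](C)(C)C(C)(C)C)c2)c(O)c1 | intermediate
13 | methyl (2R,3R)-3-(hydroxymethyl)-5-methoxy-2-[3-methoxy-4,5-bis(tert-butyldimethylsilyloxy)phenyl]-2,3-dihydro-1,4-benzodioxine-7-carboxylate (trans) | COc1cc([C@H]2Oc3cc(C(=O)OC)cc(OC)c3O[C@@H]2CO)cc(O[Si](C)(C)C(C)(C)C)c1O[Si](C)(C)C(C)(C)C | intermediate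
14 | (2R,3R)-3,7-bis(hydroxymethyl)-5-methoxy-2-[3-methoxy-4,5-bis(tert-butyldimethylsilyloxy)phenyl]-2,3-dihydro-1,4-benzodioxine | COc1cc([C@H]2Oc3cc(CO)cc(OC)c3O[C@@H]2CO)cc(O[Si](C)(C)C(C)(C)C)c1O[Si](C)(C)C(C)(C)C | intermediate
15 | (2R,3R)-3-(hydroxymethyl)-5-methoxy-2-[3-methoxy-4,5-bis(tert-butyldimethylsilyloxy)phenyl]-2,3-dihydro-1,4-benzodioxine-7-carbaldehyde | COc1cc([C@H]2Oc3cc(C=O)cc(OC)c3O[C@@H]2CO)cc(O[Si](C)(C)C(C)(C)C)c1O[Si](C)(C)C(C)(C)C | intermediate
16 | (E)-3-{(2R,3R)-3-(hydroxymethyl)-5-methoxy-2-[3-methoxy-4,5-bis(tert-butyldimethylsilyloxy)phenyl]-2,3-dihydro-1,4-benzodioxin-7-yl}prop-2-enal | COc1cc([C@H]2Oc3cc(/C=C/C=O)cc(OC)c3O[C@@H]2CO)cc(O[Si](C)(C)C(C)(C)C)c1O[Si](C)(C)C(C)(C)C | intermediate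
17 | (E)-3-[(2R,3R)-2-(3,4-dihydroxy-5-methoxyphenyl)-3-(hydroxymethyl)-5-methoxy-2,3-dihydro-1,4-benzodioxin-7-yl]prop-2-enal (CNP0103768.1) | COc1cc([C@H]2Oc3cc(/C=C/C=O)cc(OC)c3O[C@@H]2CO)cc(O)c1O | target

**Totals**
Total step count: 10. Longest linear sequence: 9 steps (from 1 through steps 1 and 3 to 10).

**Steps most likely to fail**

Step 3. The proton shift within ylide 8 may outrun the addition to the aldehyde, leaving only O–H insertion, or the facial selectivity in the chiral assembly may be poor. The fallback sets out from 3 and comes back at 10, using known auxiliary chemistry. Phenol 3 is alkylated with (4S)-4-benzyl-3-(chloroacetyl)oxazolidin-2-one (K2CO3, NaI, acetone) to give the aryloxyacetyl imide methyl 3-(benzyloxy)-4-{2-[(4S)-4-benzyl-2-oxooxazolidin-3-yl]-2-oxoethoxy}-5-methoxybenzoate F1. An Evans syn aldol reaction of its boron enolate (Bu2BOTf, iPr2NEt, CH2Cl2, −78 → 0 °C) with aldehyde 5 should give the (2S,3R) adduct methyl 4-{[(2S,3R)-1-[(4S)-4-benzyl-2-oxooxazolidin-3-yl]-3-hydroxy-3-[3-methoxy-4,5-bis(tert-butyldimethylsilyloxy)phenyl]-1-oxopropan-2-yl]oxy}-3-(benzyloxy)-5-methoxybenzoate F2, with the aryloxy-bearing centre set by the auxiliary. Reductive removal of the auxiliary (LiBH4, THF, 0 °C) gives 10 as a single carbinol epimer, which step 6 accepts as well as the mixture.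

Step 6. Ionisation of the 3,4,5-trioxygenated benzylic alcohol may be slow, and forcing the acid could cause loss of silyl groups, loss of formaldehyde from the cation, or erosion of C3 through an enol ether. The fallback sets out from 11 and comes back at 13, separating activation from ring closure. Bromotrimethylsilane (CH2Cl2, 0 °C) converts the benzylic hydroxyl selectively into the bromide, methyl 4-{[(2R)-1-bromo-3-hydroxy-1-[3-methoxy-4,5-bis(tert-butyldimethylsilyloxy)phenyl]propan-2-yl]oxy}-3-hydroxy-5-methoxybenzoate F3, which is used crude. K2CO3 in acetone at rt then closes ring B by intramolecular phenoxide displacement through the ion pair, which should favour the trans ring 13 without strong acid or heat.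

Step 1. Alkylation may occur at the wrong oxygen or twice. The fallback sets out from 1 and comes back at 3, fixing the regiochemistry by protecting the more acidic hydroxyl first. Allyl bromide with KHCO3 in DMF alkylates the 4-hydroxyl (para to the ester) as the monoanion to give methyl 4-(allyloxy)-3-hydroxy-5-methoxybenzoate F4. BnBr and K2CO3 in DMF give methyl 4-(allyloxy)-3-(benzyloxy)-5-methoxybenzoate F5. Deallylation with Pd(PPh3)4 (zerovalent palladium) and morpholine in THF returns 3.

Further compounds
F1 | step 3 | methyl 3-(benzyloxy)-4-{2-[(4S)-4-benzyl-2-oxooxazolidin-3-yl]-2-oxoethoxy}-5-methoxybenzoate | COC(=O)c1cc(OC)c(OCC(=O)N2[C@@H](Cc3ccccc3)COC2=O)c(OCc2ccccc2)c1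
F2 | step 3 | methyl 4-{[(2S,3R)-1-[(4S)-4-benzyl-2-oxooxazolidin-3-yl]-3-hydroxy-3-[3-methoxy-4,5-bis(tert-butyldimethylsilyloxy)phenyl]-1-oxopropan-2-yl]oxy}-3-(benzyloxy)-5-methoxybenzoate | COC(=O)c1cc(OC)c(O[C@H](C(=O)N2[C@@H](Cc3ccccc3)COC2=O)[C@H](O)c2cc(OC)c(O[Si](C)(C)C(C)(C)C)c(O[Si](C)(C)C(C)(C)C)c2)c(OCc2ccccc2)c1
F3 | step 6 | methyl 4-{[(2R)-1-bromo-3-hydroxy-1-[3-methoxy-4,5-bis(tert-butyldimethylsilyloxy)phenyl]propan-2-yl]oxy}-3-hydroxy-5-methoxybenzoate, both C1 epimers | COC(=O)c1cc(OC)c(O[C@H](CO)C(Br)c2cc(OC)c(O[Si](C)(C)C(C)(C)C)c(O[Si](C)(C)C(C)(C)C)c2)c(O)c1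
F4 | step 1 | methyl 4-(allyloxy)-3-hydroxy-5-methoxybenzoate | COC(=O)c1cc(O)c(OCC=C)c(OC)c1
F5 | step 1 | methyl 4-(allyloxy)-3-(benzyloxy)-5-methoxybenzoate | COC(=O)c1cc(OC)c(OCC=C)c(OCc2ccccc2)c1
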